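Assumption: methyl (2R)‑oxirane‑2‑carboxylate (methyl (R)‑glycidate, the L‑serine‑derived enantiomer) is bought enantiopure and is the only source of chirality. The target stereocentre is C3 of the chroman, which I assign as R from the given SMILES.

## Retrosynthetic overview

1. Target 19 ← desilylation of 18. The C6–prenyl bond of 18 comes from an aromatic Claisen [3,3] rearrangement of the 7‑O‑(1,1‑dimethylallyl) ether 16, made from propargyl ether 15.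
2. The dihydropyran ring (the only ring built; both benzene rings are bought) ← acid cyclodehydration of the (R)‑diol 12, phenol oxygen onto the tertiary carbinol, with C3 untouched. It is closed before the Claisen step.
3. Diol 12 ← aryl Grignard 10 opening methyl (R)‑glycidate 9 at CH2, then two MeMgBr on the ester.
4. Aryl bromide 8 ← NBS on bibenzyl 7 ← hydroboration/B‑alkyl Suzuki of styrene 5 with aryl bromide 2.
5. 2 and 5 ← 5‑bromoresorcinol 1 and 3,4‑dihydroxybenzaldehyde 3.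

## Route

Step 1
Reactants: 1 5‑bromobenzene‑1,3‑diol
Product: 2 1‑bromo‑3,5‑bis(methoxymethoxy)benzene
Conditions: MOMCl (2.5 equiv), i‑Pr2NEt, CH2Cl2, 0 °C → rt
Reagents that add atoms: chloromethyl methyl ether, COCCl
Why: Simple O‑alkylation of both phenols (MOM protection) gives ethers that survive Grignard chemistry and are removed later by acid.

Step 2
Reactants: 3 3,4‑dihydroxybenzaldehyde
Product: 4 3,4‑bis(triisopropylsilyloxy)benzaldehyde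
Conditions: TIPSOTf (2.3 equiv), 2,6‑lutidine, CH2Cl2, 0 °C → rt
Reagents that add atoms: triisopropylsilyl triflate, CC(C)[Si](OS(=O)(=O)C(F)(F)F)(C(C)C)C(C)C
Why: O‑silylation of the catechol gives aryl TIPS ethers, which are stable to the later acid and organometallic steps and are removable with fluoride at the end.

Step 3
Reactants: 4 3,4‑bis(triisopropylsilyloxy)benzaldehyde
Product: 5 4‑ethenyl‑1,2‑bis(triisopropylsilyloxy)benzene
Conditions: Ph3PCH3Br, KOtBu, THF, 0 °C → rt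
Reagents that add atoms: methyltriphenylphosphonium bromide, C[P+](c1ccccc1)(c1ccccc1)c1ccccc1.[Br-]
Why: Wittig methylenation of an unhindered aryl aldehyde with the pre‑formed ylide is reliable and leaves the silyl ethers intact.

Step 4
Reactants: 5 4‑ethenyl‑1,2‑bis(triisopropylsilyloxy)benzene; 2 1‑bromo‑3,5‑bis(methoxymethoxy)benzene
Product: 7 1‑{2‑[3,4‑bis(triisopropylsilyloxy)phenyl]ethyl}‑3,5‑bis(methoxymethoxy)benzene, via 9‑{2‑[3,4‑bis(triisopropylsilyloxy)phenyl]ethyl}‑9‑borabicyclo[3.3.1]nonane 6 (not isolated)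
Conditions: 9‑BBN, THF, rt; then 2, PdCl2(dppf) (3 mol%), aq. K3PO4, DMF, 60 °C
Reagents that add atoms: none
Why: Anti‑Markovnikov hydroboration of the styrene followed by B‑alkyl Suzuki–Miyaura coupling gives the saturated two‑carbon bridge directly, so no later hydrogenation is needed.

Step 5
Reactants: 7 1‑{2‑[3,4‑bis(triisopropylsilyloxy)phenyl]ethyl}‑3,5‑bis(methoxymethoxy)benzene
Product: 8 2‑bromo‑1‑{2‑[3,4‑bis(triisopropylsilyloxy)phenyl]ethyl}‑3,5‑bis(methoxymethoxy)benzene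
Conditions: NBS (1.0 equiv), MeCN, 0 °C, dark
Reagents that add atoms: N‑bromosuccinimide, O=C1CCC(=O)N1Br
Why: Electrophilic aromatic bromination of a 3,5‑dialkoxy‑alkylbenzene goes para to one alkoxy group (ortho to the chain), not between the two oxygens, and the bis‑silyloxy ring is much less activated.

Step 6
Reactants: 8 2‑bromo‑1‑{2‑[3,4‑bis(triisopropylsilyloxy)phenyl]ethyl}‑3,5‑bis(methoxymethoxy)benzene; 9 methyl (2R)‑oxirane‑2‑carboxylate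
Product: 12 (2R)‑1‑{2‑[2‑(3,4‑bis(triisopropylsilyloxy)phenyl)ethyl]‑4,6‑bis(methoxymethoxy)phenyl}‑3‑methylbutane‑2,3‑diol, via {2‑[2‑(3,4‑bis(triisopropylsilyloxy)phenyl)ethyl]‑4,6‑bis(methoxymethoxy)phenyl}magnesium bromide 10 (not isolated), via methyl (2R)‑3‑{2‑[2‑(3,4‑bis(triisopropylsilyloxy)phenyl)ethyl]‑4,6‑bis(methoxymethoxy)phenyl}‑2‑hydroxypropanoate 11 (not isolated)
Conditions: Mg, LiCl, THF, rt; CuI (10 mol%), 9, −40 °C; then MeMgBr (4 equiv), −40 → 0 °C; aq. NH4Cl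
Reagents that add atoms: methylmagnesium bromide, C[Mg]Br
Why: Copper‑catalysed Grignard opening of the glycidic ester occurs by SN2 at the CH2 terminus faster than ester addition at −40 °C, and the Grignard double addition to the ester then gives the tertiary carbinol; no bond to the stereocentre is made or broken, so the (R) configuration of 9 is carried into 12.

Step 7
Reactants: 12 (2R)‑1‑{2‑[2‑(3,4‑bis(triisopropylsilyloxy)phenyl)ethyl]‑4,6‑bis(methoxymethoxy)phenyl}‑3‑methylbutane‑2,3‑diol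
Product: 14 (3R)‑5‑{2‑[3,4‑bis(triisopropylsilyloxy)phenyl]ethyl}‑2,2‑dimethyl‑3,4‑dihydro‑2H‑chromene‑3,7‑diol, via 4‑[(2R)‑2,3‑dihydroxy‑3‑methylbutyl]‑5‑{2‑[3,4‑bis(triisopropylsilyloxy)phenyl]ethyl}benzene‑1,3‑diol 13 (not isolated)
Conditions: 3 M HCl in MeOH/THF, 45 °C; evaporate; p‑TsOH·H2O (0.2 equiv), ClCH2CH2Cl, 60 °C
Reagents that add atoms: none
Why: Acetal methanolysis frees both phenols and SN1 cyclodehydration then traps the tertiary cation with the ortho phenol (6‑membered ring); the C3–O bond is never broken so C3 stays R, and aryl TIPS ethers tolerate these acids.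

Step 8
Reactants: 14 (3R)‑5‑{2‑[3,4‑bis(triisopropylsilyloxy)phenyl]ethyl}‑2,2‑dimethyl‑3,4‑dihydro‑2H‑chromene‑3,7‑diol
Product: 15 (3R)‑5‑{2‑[3,4‑bis(triisopropylsilyloxy)phenyl]ethyl}‑2,2‑dimethyl‑7‑[(2‑methylbut‑3‑yn‑2‑yl)oxy]‑3,4‑dihydro‑2H‑chromen‑3‑ol
Conditions: 3‑chloro‑3‑methylbut‑1‑yne, DBU, CuCl2·2H2O (1 mol%), MeCN, 0 °C
Reagents that add atoms: 3‑chloro‑3‑methylbut‑1‑yne, C#CC(C)(C)Cl
Why: Copper‑catalysed propargylic etherification alkylates the only phenol selectively at the tertiary carbon, and the secondary alcohol does not react under these conditions.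

Step 9
Reactants: 15 (3R)‑5‑{2‑[3,4‑bis(triisopropylsilyloxy)phenyl]ethyl}‑2,2‑dimethyl‑7‑[(2‑methylbut‑3‑yn‑2‑yl)oxy]‑3,4‑dihydro‑2H‑chromen‑3‑ol
Product: 18 (3R)‑5‑{2‑[3,4‑bis(triisopropylsilyloxy)phenyl]ethyl}‑2,2‑dimethyl‑6‑(3‑methylbut‑2‑en‑1‑yl)‑3,4‑dihydro‑2H‑chromene‑3,7‑diol, via (3R)‑5‑{2‑[3,4‑bis(triisopropylsilyloxy)phenyl]ethyl}‑2,2‑dimethyl‑7‑[(2‑methylbut‑3‑en‑2‑yl)oxy]‑3,4‑dihydro‑2H‑chromen‑3‑ol 16 (not isolated), via (3R)‑5‑{2‑[3,4‑bis(triisopropylsilyloxy)phenyl]ethyl}‑3‑hydroxy‑2,2‑dimethyl‑6‑(3‑methylbut‑2‑en‑1‑yl)‑3,4‑dihydro‑2H‑chromen‑7(6H)‑one 17 (not isolated)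
Conditions: H2 (1 atm), Lindlar catalyst, quinoline, toluene, rt; filter; then 110 °C
Reagents that add atoms: none
Why: Lindlar semihydrogenation gives the tertiary allyl aryl ether, which undergoes aromatic Claisen [3,3]‑sigmatropic rearrangement and tautomerisation to the ortho‑prenylphenol; C–C bond formation is expected mainly at C6 (para to the ring oxygen) over C8 (between the two oxygens), the minor isomer being removed by chromatography, and C3 is not involved.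

Step 10
Reactants: 18 (3R)‑5‑{2‑[3,4‑bis(triisopropylsilyloxy)phenyl]ethyl}‑2,2‑dimethyl‑6‑(3‑methylbut‑2‑en‑1‑yl)‑3,4‑dihydro‑2H‑chromene‑3,7‑diol
Product: 19 (3R)‑5‑[2‑(3,4‑dihydroxyphenyl)ethyl]‑2,2‑dimethyl‑6‑(3‑methylbut‑2‑en‑1‑yl)‑3,4‑dihydro‑2H‑chromene‑3,7‑diol
Conditions: TBAF (2.2 equiv), AcOH (2.2 equiv), THF, 0 °C, Ar
Reagents that add atoms: none
Why: Buffered fluoride desilylation frees the catechol without acid, so the ortho‑prenylphenol cannot cyclise and the catechol is not exposed to strong base.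

## Compound list

1 | 5‑bromobenzene‑1,3‑diol | Oc1cc(O)cc(Br)c1 | starting material
2 | 1‑bromo‑3,5‑bis(methoxymethoxy)benzene | COCOc1cc(Br)cc(OCOC)c1 | intermediate
3 | 3,4‑dihydroxybenzaldehyde | O=Cc1ccc(O)c(O)c1 | starting material
4 | 3,4‑bis(triisopropylsilyloxy)benzaldehyde | O=Cc1ccc(O[Si](C(C)C)(C(C)C)C(C)C)c(O[Si](C(C)C)(C(C)C)C(C)C)c1 | intermediate
5 | 4‑ethenyl‑1,2‑bis(triisopropylsilyloxy)benzene | C=Cc1ccc(O[Si](C(C)C)(C(C)C)C(C)C)c(O[Si](C(C)C)(C(C)C)C(C)C)c1 | intermediate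
6 | 9‑{2‑[3,4‑bis(triisopropylsilyloxy)phenyl]ethyl}‑9‑borabicyclo[3.3.1]nonane | B1(CCc2ccc(O[Si](C(C)C)(C(C)C)C(C)C)c(O[Si](C(C)C)(C(C)C)C(C)C)c2)C2CCCC1CCC2 | intermediate (not isolated)
7 | 1‑{2‑[3,4‑bis(triisopropylsilyloxy)phenyl]ethyl}‑3,5‑bis(methoxymethoxy)benzene | COCOc1cc(CCc2ccc(O[Si](C(C)C)(C(C)C)C(C)C)c(O[Si](C(C)C)(C(C)C)C(C)C)c2)cc(OCOC)c1 | intermediate
8 | 2‑bromo‑1‑{2‑[3,4‑bis(triisopropylsilyloxy)phenyl]ethyl}‑3,5‑bis(methoxymethoxy)benzene | COCOc1cc(OCOC)c(Br)c(CCc2ccc(O[Si](C(C)C)(C(C)C)C(C)C)c(O[Si](C(C)C)(C(C)C)C(C)C)c2)c1 | intermediate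
9 | methyl (2R)‑oxirane‑2‑carboxylate | COC(=O)[C@H]1CO1 | starting material
10 | {2‑[2‑(3,4‑bis(triisopropylsilyloxy)phenyl)ethyl]‑4,6‑bis(methoxymethoxy)phenyl}magnesium bromide | COCOc1cc(OCOC)c([Mg]Br)c(CCc2ccc(O[Si](C(C)C)(C(C)C)C(C)C)c(O[Si](C(C)C)(C(C)C)C(C)C)c2)c1 | intermediate (not isolated)
11 | methyl (2R)‑3‑{2‑[2‑(3,4‑bis(triisopropylsilyloxy)phenyl)ethyl]‑4,6‑bis(methoxymethoxy)phenyl}‑2‑hydroxypropanoate | COC(=O)[C@H](O)Cc1c(OCOC)cc(OCOC)cc1CCc1ccc(O[Si](C(C)C)(C(C)C)C(C)C)c(O[Si](C(C)C)(C(C)C)C(C)C)c1 | intermediate (not isolated)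
12 | (2R)‑1‑{2‑[2‑(3,4‑bis(triisopropylsilyloxy)phenyl)ethyl]‑4,6‑bis(methoxymethoxy)phenyl}‑3‑methylbutane‑2,3‑diol | CC(C)(O)[C@H](O)Cc1c(OCOC)cc(OCOC)cc1CCc1ccc(O[Si](C(C)C)(C(C)C)C(C)C)c(O[Si](C(C)C)(C(C)C)C(C)C)c1 | intermediate
13 | 4‑[(2R)‑2,3‑dihydroxy‑3‑methylbutyl]‑5‑{2‑[3,4‑bis(triisopropylsilyloxy)phenyl]ethyl}benzene‑1,3‑diol | CC(C)(O)[C@H](O)Cc1c(O)cc(O)cc1CCc1ccc(O[Si](C(C)C)(C(C)C)C(C)C)c(O[Si](C(C)C)(C(C)C)C(C)C)c1 | intermediate (not isolated)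
14 | (3R)‑5‑{2‑[3,4‑bis(triisopropylsilyloxy)phenyl]ethyl}‑2,2‑dimethyl‑3,4‑dihydro‑2H‑chromene‑3,7‑diol | Oc1cc2c(c(CCc3ccc(O[Si](C(C)C)(C(C)C)C(C)C)c(O[Si](C(C)C)(C(C)C)C(C)C)c3)c1)C[C@@H](O)C(C)(C)O2 | intermediate
15 | (3R)‑5‑{2‑[3,4‑bis(triisopropylsilyloxy)phenyl]ethyl}‑2,2‑dimethyl‑7‑[(2‑methylbut‑3‑yn‑2‑yl)oxy]‑3,4‑dihydro‑2H‑chromen‑3‑ol | C#CC(C)(C)Oc1cc2c(c(CCc3ccc(O[Si](C(C)C)(C(C)C)C(C)C)c(O[Si](C(C)C)(C(C)C)C(C)C)c3)c1)C[C@@H](O)C(C)(C)O2 | intermediate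
16 | (3R)‑5‑{2‑[3,4‑bis(triisopropylsilyloxy)phenyl]ethyl}‑2,2‑dimethyl‑7‑[(2‑methylbut‑3‑en‑2‑yl)oxy]‑3,4‑dihydro‑2H‑chromen‑3‑ol | C=CC(C)(C)Oc1cc2c(c(CCc3ccc(O[Si](C(C)C)(C(C)C)C(C)C)c(O[Si](C(C)C)(C(C)C)C(C)C)c3)c1)C[C@@H](O)C(C)(C)O2 | intermediate (not isolated)
17 | (3R)‑5‑{2‑[3,4‑bis(triisopropylsilyloxy)phenyl]ethyl}‑3‑hydroxy‑2,2‑dimethyl‑6‑(3‑methylbut‑2‑en‑1‑yl)‑3,4‑dihydro‑2H‑chromen‑7(6H)‑one (C6 epimers) | CC(C)=CCC1C(=O)C=C2OC(C)(C)[C@H](O)CC2=C1CCc1ccc(O[Si](C(C)C)(C(C)C)C(C)C)c(O[Si](C(C)C)(C(C)C)C(C)C)c1 | intermediate (not isolated)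
18 | (3R)‑5‑{2‑[3,4‑bis(triisopropylsilyloxy)phenyl]ethyl}‑2,2‑dimethyl‑6‑(3‑methylbut‑2‑en‑1‑yl)‑3,4‑dihydro‑2H‑chromene‑3,7‑diol | CC(C)=CCc1c(O)cc2c(c1CCc1ccc(O[Si](C(C)C)(C(C)C)C(C)C)c(O[Si](C(C)C)(C(C)C)C(C)C)c1)C[C@@H](O)C(C)(C)O2 | intermediate
19 | (3R)‑5‑[2‑(3,4‑dihydroxyphenyl)ethyl]‑2,2‑dimethyl‑6‑(3‑methylbut‑2‑en‑1‑yl)‑3,4‑dihydro‑2H‑chromene‑3,7‑diol | CC(C)=CCc1c(O)cc2c(c1CCc1ccc(O)c(O)c1)C[C@@H](O)C(C)(C)O2 | target

## Step count and risks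

Total steps: 10. Longest linear sequence: 9 (3 → 4 → 5 → 7 → 8 → 12 → 14 → 15 → 18 → 19); step 1 is the only side branch.

**Step 9, Claisen regiochemistry.** The allyl terminus can bond to C6 (wanted) or C8; the preference for C6 is electronic and may be only modest. The fallback sets out from 14 and comes back to the route at 18, replacing steps 8 and 9. NBS (1 equiv, CH2Cl2, −40 °C) brominates 14 at C6, the position para to the ring oxygen as in step 5, to give (3R)‑6‑bromo‑5‑{2‑[3,4‑bis(triisopropylsilyloxy)phenyl]ethyl}‑2,2‑dimethyl‑3,4‑dihydro‑2H‑chromene‑3,7‑diol F1. A Suzuki–Miyaura coupling of F1 with prenylboronic acid pinacol ester, using a bulky biaryl di‑tert‑butylphosphine ligand that favours the linear product (Pd(OAc)2, K3PO4, THF/H2O, 40 °C), then gives 18 with the position fixed by the bromide.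

**Step 7, MOM cleavage and cyclodehydration.** Possible failures are pinacol‑type hydride shift of the tertiary cation, capture of the diol as a methylene acetal, or partial silyl loss. The fallback sets out from 8 and comes back at 14, and uses the enantiomeric epoxide because it inverts C3 once. Step 6 is run with methyl (2S)‑oxirane‑2‑carboxylate to give (2S)‑1‑{2‑[2‑(3,4‑bis(triisopropylsilyloxy)phenyl)ethyl]‑4,6‑bis(methoxymethoxy)phenyl}‑3‑methylbutane‑2,3‑diol F3. MsCl/Et3N (CH2Cl2, 0 °C) sulfonylates only the secondary hydroxyl to give (2S)‑1‑{2‑[2‑(3,4‑bis(triisopropylsilyloxy)phenyl)ethyl]‑4,6‑bis(methoxymethoxy)phenyl}‑3‑hydroxy‑3‑methylbutan‑2‑yl methanesulfonate F4. K2CO3/MeOH closes it with inversion to (3R)‑3‑({2‑[2‑(3,4‑bis(triisopropylsilyloxy)phenyl)ethyl]‑4,6‑bis(methoxymethoxy)phenyl}methyl)‑2,2‑dimethyloxirane F5. Catalytic BF3·OEt2 (CH2Cl2, −40 °C) opens the epoxide at its tertiary carbon with the neighbouring MOM‑ether oxygen, which loses its MOM group, to give (3R)‑5‑{2‑[3,4‑bis(triisopropylsilyloxy)phenyl]ethyl}‑7‑(methoxymethoxy)‑2,2‑dimethyl‑3,4‑dihydro‑2H‑chromen‑3‑ol F6. Brief HCl/MeOH at rt removes the last MOM group to give 14.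

**Step 6, one‑pot Grignard/epoxide/ester sequence.** The aryl Grignard may attack the ester, or the hindered aryl group may open the glycidate sluggishly. The fallback sets out from 9 (with Grignard 10 made from 8 as before) and comes back at 12; it reverses the order of events. MeLi (2.1 equiv, THF, −78 °C) adds twice to the ester of 9 without touching the epoxide to give 2‑[(2R)‑oxiran‑2‑yl]propan‑2‑ol F2, used as its lithium alkoxide solution. Grignard 10 with CuI (10 mol%, −30 → 0 °C) then opens this ester‑free terminal epoxide at CH2 to give 12.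

## Further compounds

F1 | step 9 | (3R)‑6‑bromo‑5‑{2‑[3,4‑bis(triisopropylsilyloxy)phenyl]ethyl}‑2,2‑dimethyl‑3,4‑dihydro‑2H‑chromene‑3,7‑diol | Brc1c(O)cc2c(c1CCc1ccc(O[Si](C(C)C)(C(C)C)C(C)C)c(O[Si](C(C)C)(C(C)C)C(C)C)c1)C[C@@H](O)C(C)(C)O2
F2 | step 6 | 2‑[(2R)‑oxiran‑2‑yl]propan‑2‑ol | CC(C)(O)[C@H]1CO1
F3 | step 7 | (2S)‑1‑{2‑[2‑(3,4‑bis(triisopropylsilyloxy)phenyl)ethyl]‑4,6‑bis(methoxymethoxy)phenyl}‑3‑methylbutane‑2,3‑diol | CC(C)(O)[C@@H](O)Cc1c(OCOC)cc(OCOC)cc1CCc1ccc(O[Si](C(C)C)(C(C)C)C(C)C)c(O[Si](C(C)C)(C(C)C)C(C)C)c1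
F4 | step 7 | (2S)‑1‑{2‑[2‑(3,4‑bis(triisopropylsilyloxy)phenyl)ethyl]‑4,6‑bis(methoxymethoxy)phenyl}‑3‑hydroxy‑3‑methylbutan‑2‑yl methanesulfonate | CC(C)(O)[C@@H](OS(C)(=O)=O)Cc1c(OCOC)cc(OCOC)cc1CCc1ccc(O[Si](C(C)C)(C(C)C)C(C)C)c(O[Si](C(C)C)(C(C)C)C(C)C)c1
F5 | step 7 | (3R)‑3‑({2‑[2‑(3,4‑bis(triisopropylsilyloxy)phenyl)ethyl]‑4,6‑bis(methoxymethoxy)phenyl}methyl)‑2,2‑dimethyloxirane | CC1(C)O[C@@H]1Cc1c(OCOC)cc(OCOC)cc1CCc1ccc(O[Si](C(C)C)(C(C)C)C(C)C)c(O[Si](C(C)C)(C(C)C)C(C)C)c1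
F6 | step 7 | (3R)‑5‑{2‑[3,4‑bis(triisopropylsilyloxy)phenyl]ethyl}‑7‑(methoxymethoxy)‑2,2‑dimethyl‑3,4‑dihydro‑2H‑chromen‑3‑ol | COCOc1cc2c(c(CCc3ccc(O[Si](C(C)C)(C(C)C)C(C)C)c(O[Si](C(C)C)(C(C)C)C(C)C)c3)c1)C[C@@H](O)C(C)(C)O2
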